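(The numbers in the tables are simulated for substances that don't exist.)

Links rise, then fall.

| flask | solid first end groups | second end groups | temperature | remark | time |
|---|---|---|---|---|---|
| maple | 0.10 M | 0.102 M | 100 °C | the very flask that is asked about, followed so far |  |
| cedar | 0.10 M | 0.102 M | 106 °C | run made earlier |  |
| flask | 0.10 M | 0.102 M | 100 °C |  | 6.0 d |

| run | time / h | links / % | solid first end groups / % |
|---|---|---|---|
| maple | 8.00 | 52 | 4 |
| maple | 20.0 | 74 | 1 |
| maple | 40.0 | 70 | 0 |
| maple | 60.0 | 63 | 0 |
| maple | 96.0 | 51 | 0 |
| cedar | 8.00 | 60 | 0 |
| cedar | 20.0 | 72 | 0 |
| cedar | 40.0 | 60 | 1 |
| cedar | 60.0 | 51 | 0 |
| cedar | 96.0 | 40 | 0 |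

(each reading ± 1.5 percentage points)

- what is added takes up no volume worth counting
- at the start none of the solid first end groups is in solution

- alpha: change nothing and wait 40 h more
- theta: at 6.0 d take out 90% of the by-product then present, then wait 40 h
- eta: at 6.0 d add second end groups, 100% of the amount charged, then wait 40 h
- gamma: at 6.0 d raise the temperature by 15 K, then wait 40 h

- links, in percent of the solid first end groups first charged, at 6.0 d
- the remedy with the largest gain of links, or "none" below 2 percentage points (alpha / theta / eta / gamma / none)
- links present, in percent of the solid first end groups first charged, after alpha
- links present, in percent of the solid first end groups first charged, after eta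

In the maple run, links read 74% at 20.0 h and 51% at 96.0 h, while solid first end groups, the limiting reagent at 0.10 M against 0.102 M of second end groups, have stopped showing. One reversible step climbs towards its balance and does not come back down, so a second path is at work, and near that peak control passes from the making of links to their loss.

My own reckoning takes that loss to be links meeting by-product. The two are born one for one and lost one for one, so they stand at equal concentration, the loss rate goes as [links][by-product], and once the making of links has faded the reciprocal of [links] climbs close to a straight line. Between 40.0 h and 96.0 h the maple readings give 0.0950 L mol⁻¹ h⁻¹. This climb per hour, net of any links still being made, is carried on as the net drain constant κ: a reading with their scatter, which understates the loss step itself while making goes on. The cedar run reads 0.149 L mol⁻¹ h⁻¹, larger, so heat speeds the drain and gamma loses.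

From the last maple reading, κ carries links to 41.4% at 6.0 d and to 35.8% after alpha. Taking out 90% of the by-product slows the drain by that share, and links still lose 0.65 percentage points, so theta holds them without a gain. If the missing share is drained material, added second end groups find little to bind, and eta follows alpha. My answer is none.

The forecast gives 40% and 33%, but chooses eta with 72%, on the ground that “Adding second end groups meets about 60% dissolved first groups”. The two part on the missing share: drained, or dissolved and waiting.

The flask gives 39.6% at 6.0 d, 33.5% after alpha and 34.4% after eta, while theta moves links by −0.21 points; the answer is none.

    first end groups + second end groups → links + by-product (k = 0.0420 L mol⁻¹ min⁻¹, Ea = 66.0 kJ mol⁻¹)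
    links + by-product → side product (k = 0.00210 L mol⁻¹ min⁻¹, Ea = 91.0 kJ mol⁻¹)
    solid first end groups ⇌ first end groups, rate k3*(cs3 - [first end groups]) while solid is left; crystals form when [first end groups] > cs3 (solubility = 0.0540 M, k = 0.0110 min⁻¹)
    (constants at 100 °C)

At 144 h the maple flask holds 58.5% side product against 1.87% first end groups. In the flask charged with 0.025 M of solid first end groups, counted as links from the start, κ gives 74.5% at 6.0 d, and that flask holds 69.9%. The maple flask is not at rest: links are made at 0.0925 of the rate of their loss. From 39.6%, κ carries them to 6.74% at 1440 h, and left that long the flask stands at 5.42% links with 94.6% side product.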